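**Retrosynthetic overview**

1. The target is (4R)-7-hydroxy-4-(4-hydroxyphenyl)-6-(4-methoxy-2-oxo-2H-pyran-6-yl)-5-methylchroman-2-one; the last disconnection opens the lactone (O1–C2) and puts tert-butyl groups on both phenols and on the acid.
2. The strategy rests on the benzene ring of the chromanone (C4a side chain, C5 CH3, C6 pyranonyl, C7 O, C8 H, C8a O), a fully differentiated resorcinol whose meta oxygens flank the only ring hydrogen. It is made from open chain in one operation: C5–C6 by Wolff shift of an α-diazo ketone, C8–C8a and C6–C7 by [2+2] of the resulting pyranonyl vinylketene with tert-butoxyacetylene, C4a–C8a by 6π closure.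
3. The diazo ketone comes from diazo transfer to a (2-oxoalkyl)pyranone, itself made by vinylogous aldol of lithiated 4-methoxy-6-methyl-2-pyranone with an (E)-2-methyl-enal and oxidation; the enal comes from E-selective allylic oxidation of a prenyl-type alkene.
4. The stereocentre (C4 of the target) is set first, by rhodium/BINAP 1,4-addition of an arylboronic acid to tert-butyl 5-methylhexa-2,4-dienoate, and is never α to a carbonyl group afterwards.
5. Ring order: pyranone (bought), benzene ring (key step), lactone ring (last step).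

Key step: step 9

Assumption 1: the aryl-bearing carbon has one and the same spatial arrangement throughout. It is named S while its third substituent is an alkenyl or sp3 carbon and R once that substituent is the new benzene ring, which outranks the 4-oxyphenyl group.

Assumption 2: the sense of induction in step 2 follows the quadrant model for (E)-enoates; if correlation at the adduct shows the other sense, (R)-BINAP is used and nothing else changes.

Assumption 3: the ketenophile is tert-butoxyacetylene, an established terminal ynol ether, because a silyl ynol ether with a free alkyne CH has no dependable preparation. tert-Butyl is therefore used on all three oxygens so that one acidolysis ends the synthesis.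

**Route**

Step 1
Reactants: 1 3-methylbut-2-enal; 2 tert-butyl (triphenyl-λ5-phosphanylidene)acetate
Product: 3 tert-butyl (2E)-5-methylhexa-2,4-dienoate
Conditions: CH2Cl2, rt
Reagents that add atoms: none
Why: Wittig olefination; the ester-stabilised ylide should give the (2E)-dienoate.

Step 2
Reactants: 3 tert-butyl (2E)-5-methylhexa-2,4-dienoate; 4 (4-tert-butoxyphenyl)boronic acid
Product: 5 tert-butyl (3S)-3-(4-tert-butoxyphenyl)-5-methylhex-4-enoate
Conditions: 4 (2 equiv), [Rh(OH)((S)-binap)]2 (3 mol % Rh), dioxane/H2O (10:1), 50 °C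
Reagents that add atoms: none
Why: Hayashi–Miyaura asymmetric 1,4-addition; the arylrhodium inserts C2=C3 on the face fixed by (S)-BINAP (α-si by the quadrant model, the sense that gives (R)-3-arylbutanoates from crotonates, here named 3S because the alkenyl group outranks CH2CO2tBu), and transfer to C5 is disfavoured because it would create a quaternary carbon.

Step 3
Reactants: 5 tert-butyl (3S)-3-(4-tert-butoxyphenyl)-5-methylhex-4-enoate
Product: 7 tert-butyl (3S,4E)-3-(4-tert-butoxyphenyl)-5-methyl-6-oxohex-4-enoate, via (E)-allylic alcohol 6 (not isolated)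
Conditions: SeO2 (0.5 equiv), t-BuOOH (3 equiv), CH2Cl2, 0 °C to rt; then MnO2, CH2Cl2, rt
Reagents that add atoms: tert-butyl hydroperoxide, CC(C)(C)OO; selenium dioxide (oxygen relay), O=[Se]=O
Why: Selenium dioxide allylic oxidation (ene reaction, then [2,3]-shift) takes the methyl trans to the chain on the more substituted alkene carbon, does not touch C3–H on the less substituted terminus, and MnO2 converges alcohol and aldehyde on the (E)-enal.

Step 4
Reactants: 7 tert-butyl (3S,4E)-3-(4-tert-butoxyphenyl)-5-methyl-6-oxohex-4-enoate; 8 4-methoxy-6-methyl-2H-pyran-2-one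
Product: 10 tert-butyl (3S,4E)-3-(4-tert-butoxyphenyl)-6-hydroxy-7-(4-methoxy-2-oxo-2H-pyran-6-yl)-5-methylhept-4-enoate (both C6 epimers), via lithiated pyranone 9 (not isolated)
Conditions: 8 (1.3 equiv), LiN(iPr)2 (1.3 equiv), THF, −78 °C; then 7, −78 °C; AcOH quench at −78 °C
Reagents that add atoms: none
Why: Vinylogous aldol addition; the base removes a proton from the C6 methyl of the pyranone and the trienolate adds 1,2 to the aldehyde at −78 °C faster than it can deprotonate C3–H or attack the tert-butyl ester, and the new carbinol centre is erased in step 5.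

Step 5
Reactants: 10 tert-butyl (3S,4E)-3-(4-tert-butoxyphenyl)-6-hydroxy-7-(4-methoxy-2-oxo-2H-pyran-6-yl)-5-methylhept-4-enoate
Product: 11 tert-butyl (3S,4E)-3-(4-tert-butoxyphenyl)-7-(4-methoxy-2-oxo-2H-pyran-6-yl)-5-methyl-6-oxohept-4-enoate
Conditions: Dess–Martin periodinane (1.2 equiv), CH2Cl2, 0 °C to rt
Reagents that add atoms: none
Why: Dess–Martin oxidation of the secondary allylic alcohol under non-basic conditions, which avoids β-elimination towards the pyranone and leaves C3 alone.

Step 6
Reactants: 11 tert-butyl (3S,4E)-3-(4-tert-butoxyphenyl)-7-(4-methoxy-2-oxo-2H-pyran-6-yl)-5-methyl-6-oxohept-4-enoate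
Product: 12 tert-butyl (3S,4E)-3-(4-tert-butoxyphenyl)-7-diazo-7-(4-methoxy-2-oxo-2H-pyran-6-yl)-5-methyl-6-oxohept-4-enoate
Conditions: 4-acetamidobenzenesulfonyl azide (1.2 equiv), DBU (1.2 equiv, added last), MeCN, 0 °C; pH 7 buffer quench
Reagents that add atoms: 4-acetamidobenzenesulfonyl azide, CC(=O)Nc1ccc(cc1)S(=O)(=O)N=[N+]=[N-]
Why: Regitz diazo transfer to the methylene flanked by the ketone and pyranone C6, by far the most acidic site, so the base is taken up there and not at the γ-position C3.

Step 7
Reactants: 13 trichloroethene; 14 potassium tert-butoxide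
Product: 16 (E)-1-tert-butoxy-1,2-dichloroethene, via dichloroethyne 15 (not isolated)
Conditions: KOtBu (1.1 equiv), THF, −40 °C to rt
Reagents that add atoms: none
Why: Greene-type synthesis of 1,2-dichlorovinyl ethers; loss of HCl gives dichloroethyne in solution, to which tert-butoxide and a proton add anti.

Step 8
Reactants: 16 (E)-1-tert-butoxy-1,2-dichloroethene
Product: 19 tert-butoxyethyne, via tert-butyl chloroethynyl ether 17 (not isolated), via lithium tert-butoxyacetylide 18 (not isolated)
Conditions: n-BuLi (2.1 equiv), Et2O, −78 to −40 °C; MeOH, −78 °C; cold aqueous wash; kept as a titrated solution at −20 °C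
Reagents that add atoms: none
Why: Dehydrochlorination followed by chlorine–lithium exchange gives the lithium alkoxyacetylide, which is protonated cold; the ynol ether is handled cold because it loses isobutene on warming.

Step 9
Reactants: 12 tert-butyl (3S,4E)-3-(4-tert-butoxyphenyl)-7-diazo-7-(4-methoxy-2-oxo-2H-pyran-6-yl)-5-methyl-6-oxohept-4-enoate; 19 tert-butoxyethyne
Product: 24 tert-butyl (3R)-3-[4-tert-butoxy-6-hydroxy-3-(4-methoxy-2-oxo-2H-pyran-6-yl)-2-methylphenyl]-3-(4-tert-butoxyphenyl)propanoate, via pyranonyl vinylketene 20 (not isolated), via 4-alkenylcyclobutenone 21 (not isolated), via dienylketene 22 (not isolated), via cyclohexa-2,4-dienone 23 (not isolated)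
Conditions: 19 (4 equiv), degassed toluene (0.02 M), hν (blue LED, 420–450 nm), 10 °C; then Ar purge to remove excess 19, 80 °C
Reagents that add atoms: none
Why: Light expels N2 from 12 and the alkenyl group shifts from the carbonyl carbon to the diazo carbon (Wolff rearrangement, C5–C6) to give vinylketene 20, whose carbonyl carbon bonds to the nucleophilic CH of the ynol ether and whose α-carbon bonds to the alkoxy-bearing carbon in a [2+2] cycloaddition (C8–C8a, C6–C7) that gives cyclobutenone 21. On warming, 21 opens by 4π electrocyclic reaction to dienylketene 22, a 6π electrocyclic closure between the ketene carbon and the alkene CH (C4a–C8a) closes the benzene ring as dienone 23, and tautomerisation gives phenol 24. The closest known reaction type is the second-generation Danheiser benzannulation (photo-Wolff of an α-diazo ketone, ketene trapped by an alkoxy- or siloxyalkyne), applied here to a diazo carbon that carries a pyranonyl group. No stereocentre is created, since the ring centres of 21 and 23 vanish on aromatisation and the existing centre only changes its descriptor from S to R. The step needs the [2+2] regiochemistry that puts C8–H between the two oxygens, which the polarisation of ketene and ynol ether secures, and closure on the acyclic C4=C5 alkene instead of C5'=C6' of the pyranone, which is favoured because the pyranone keeps its cyclic conjugation and because reversible opening of 21 lets both dienylketene geometries drain through the aromatising path. Excitation above 400 nm addresses the diazo chromophore and spares the pyranone, the phenol appears only in the dark thermal stage when no ketene is left to acylate it, and the neutral conditions protect the allylic, benzylic C–H.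

Step 10
Reactants: 24 tert-butyl (3R)-3-[4-tert-butoxy-6-hydroxy-3-(4-methoxy-2-oxo-2H-pyran-6-yl)-2-methylphenyl]-3-(4-tert-butoxyphenyl)propanoate
Product: 26 (4R)-7-hydroxy-4-(4-hydroxyphenyl)-6-(4-methoxy-2-oxo-2H-pyran-6-yl)-5-methyl-3,4-dihydro-2H-chromen-2-one, via trihydroxy acid 25 (not isolated)
Conditions: CF3CO2H/CH2Cl2 (1:3), 0 °C to rt, Ar sweep; evaporation from toluene, 40 °C
Reagents that add atoms: none
Why: Acidolysis removes the three tert-butyl groups as isobutene, and the C8a hydroxyl then closes the six-membered lactone onto the acid (acid-catalysed lactonisation, held in place by the C5 methyl and the C4 aryl group); C4 has no acidifying neighbour and should keep its configuration.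

**Compound list**

1 | 3-methylbut-2-enal | CC(C)=CC=O | starting material
2 | tert-butyl (triphenyl-λ5-phosphanylidene)acetate | CC(C)(C)OC(=O)C=P(c1ccccc1)(c1ccccc1)c1ccccc1 | starting material
3 | tert-butyl (2E)-5-methylhexa-2,4-dienoate | CC(C)=C/C=C/C(=O)OC(C)(C)C | intermediate
4 | (4-tert-butoxyphenyl)boronic acid | CC(C)(C)Oc1ccc(B(O)O)cc1 | starting material
5 | tert-butyl (3S)-3-(4-tert-butoxyphenyl)-5-methylhex-4-enoate | CC(C)=C[C@@H](c1ccc(OC(C)(C)C)cc1)CC(=O)OC(C)(C)C | intermediate
6 | tert-butyl (3S,4E)-3-(4-tert-butoxyphenyl)-6-hydroxy-5-methylhex-4-enoate | OC/C(C)=C/[C@@H](c1ccc(OC(C)(C)C)cc1)CC(=O)OC(C)(C)C | intermediate (not isolated)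
7 | tert-butyl (3S,4E)-3-(4-tert-butoxyphenyl)-5-methyl-6-oxohex-4-enoate | O=C/C(C)=C/[C@@H](c1ccc(OC(C)(C)C)cc1)CC(=O)OC(C)(C)C | intermediate
8 | 4-methoxy-6-methyl-2H-pyran-2-one | COc1cc(C)oc(=O)c1 | starting material
9 | [(4-methoxy-2-oxo-2H-pyran-6-yl)methyl]lithium (lithiated pyranone) | [Li]Cc1cc(OC)cc(=O)o1 | intermediate (not isolated)
10 | tert-butyl (3S,4E)-3-(4-tert-butoxyphenyl)-6-hydroxy-7-(4-methoxy-2-oxo-2H-pyran-6-yl)-5-methylhept-4-enoate (both C6 epimers) | COc1cc(CC(O)/C(C)=C/[C@@H](c2ccc(OC(C)(C)C)cc2)CC(=O)OC(C)(C)C)oc(=O)c1 | intermediate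
11 | tert-butyl (3S,4E)-3-(4-tert-butoxyphenyl)-7-(4-methoxy-2-oxo-2H-pyran-6-yl)-5-methyl-6-oxohept-4-enoate | COc1cc(CC(=O)/C(C)=C/[C@@H](c2ccc(OC(C)(C)C)cc2)CC(=O)OC(C)(C)C)oc(=O)c1 | intermediate
12 | tert-butyl (3S,4E)-3-(4-tert-butoxyphenyl)-7-diazo-7-(4-methoxy-2-oxo-2H-pyran-6-yl)-5-methyl-6-oxohept-4-enoate | COc1cc(C(=[N+]=[N-])C(=O)/C(C)=C/[C@@H](c2ccc(OC(C)(C)C)cc2)CC(=O)OC(C)(C)C)oc(=O)c1 | intermediate
13 | trichloroethene | ClC=C(Cl)Cl | starting material
14 | potassium tert-butoxide | CC(C)(C)[O-].[K+] | starting material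
15 | dichloroethyne | ClC#CCl | intermediate (not isolated)
16 | (E)-1-tert-butoxy-1,2-dichloroethene | CC(C)(C)O/C(Cl)=C\Cl | intermediate
17 | 1-tert-butoxy-2-chloroethyne | CC(C)(C)OC#CCl | intermediate (not isolated)
18 | lithium tert-butoxyacetylide | CC(C)(C)OC#C[Li] | intermediate (not isolated)
19 | tert-butoxyethyne | CC(C)(C)OC#C | intermediate
20 | tert-butyl (3S,4E)-3-(4-tert-butoxyphenyl)-6-(4-methoxy-2-oxo-2H-pyran-6-yl)-5-methyl-7-oxohepta-4,6-dienoate (vinylketene) | COc1cc(C(=C=O)/C(C)=C/[C@@H](c2ccc(OC(C)(C)C)cc2)CC(=O)OC(C)(C)C)oc(=O)c1 | intermediate (not isolated)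
21 | tert-butyl (3S,4E)-5-[2-tert-butoxy-1-(4-methoxy-2-oxo-2H-pyran-6-yl)-4-oxocyclobut-2-en-1-yl]-3-(4-tert-butoxyphenyl)hex-4-enoate (both ring epimers) | COc1cc(C2(/C(C)=C/[C@@H](c3ccc(OC(C)(C)C)cc3)CC(=O)OC(C)(C)C)C(=O)C=C2OC(C)(C)C)oc(=O)c1 | intermediate (not isolated)
22 | tert-butyl (3S,4E,6Z)-7-tert-butoxy-3-(4-tert-butoxyphenyl)-6-(4-methoxy-2-oxo-2H-pyran-6-yl)-5-methyl-9-oxonona-4,6,8-trienoate (dienylketene) | O=C=C/C(OC(C)(C)C)=C(c1cc(OC)cc(=O)o1)\C(C)=C\[C@@H](c1ccc(OC(C)(C)C)cc1)CC(=O)OC(C)(C)C | intermediate (not isolated)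
23 | tert-butyl (3S)-3-[4-tert-butoxy-3-(4-methoxy-2-oxo-2H-pyran-6-yl)-2-methyl-6-oxocyclohexa-2,4-dien-1-yl]-3-(4-tert-butoxyphenyl)propanoate (both ring epimers) | COc1cc(C2=C(C)C([C@@H](c3ccc(OC(C)(C)C)cc3)CC(=O)OC(C)(C)C)C(=O)C=C2OC(C)(C)C)oc(=O)c1 | intermediate (not isolated)
24 | tert-butyl (3R)-3-[4-tert-butoxy-6-hydroxy-3-(4-methoxy-2-oxo-2H-pyran-6-yl)-2-methylphenyl]-3-(4-tert-butoxyphenyl)propanoate | COc1cc(-c2c(OC(C)(C)C)cc(O)c(c2C)[C@@H](c2ccc(OC(C)(C)C)cc2)CC(=O)OC(C)(C)C)oc(=O)c1 | intermediate
25 | (3R)-3-[4,6-dihydroxy-3-(4-methoxy-2-oxo-2H-pyran-6-yl)-2-methylphenyl]-3-(4-hydroxyphenyl)propanoic acid | COc1cc(-c2c(O)cc(O)c(c2C)[C@@H](c2ccc(O)cc2)CC(=O)O)oc(=O)c1 | intermediate (not isolated)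
26 | (4R)-7-hydroxy-4-(4-hydroxyphenyl)-6-(4-methoxy-2-oxo-2H-pyran-6-yl)-5-methyl-3,4-dihydro-2H-chromen-2-one | COc1cc(-c2c(O)cc3c(c2C)[C@@H](c2ccc(O)cc2)CC(=O)O3)oc(=O)c1 | target

**Step count and risk**

Total steps: 10. Longest linear sequence: 8 (steps 1–6, 9, 10); the ynol ether branch is steps 7–8.

Steps most likely to fail:

1. Step 9. The carbene or the short-lived ketene may be consumed before the [2+2] (continued irradiation of the pyranone or of the cyclobutenone, decay of the heat-sensitive ynol ether in the light path, acylation or dimerisation), or the dienylketene may close onto the pyranone. Fallback, setting out from 12 and coming back at 24: the ketene is generated in the dark. Brief irradiation (or heating) of 12 in THF/water lets water capture the ketene (Arndt–Eistert-type homologation) and should give (3E,5S)-7-tert-butoxy-5-(4-tert-butoxyphenyl)-2-(4-methoxy-2-oxo-2H-pyran-6-yl)-3-methyl-7-oxohept-3-enoic acid F1. The neutral chlorinating agent 1-chloro-N,N,2-trimethylprop-1-en-1-amine converts it into tert-butyl (3S,4E)-3-(4-tert-butoxyphenyl)-7-chloro-6-(4-methoxy-2-oxo-2H-pyran-6-yl)-5-methyl-7-oxohept-4-enoate F2. Slow addition of Et3N to F2 and 19 in toluene at 0 °C should form vinylketene 20 by dehydrochlorination, and warming to 80 °C completes the same cascade to 24.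

2. Step 2. Aryl transfer may go partly to C5 (1,6-addition) or with poor facial selectivity on the dienoate, and the electron-rich boronic acid may protodeboronate. Fallback, setting out from 2 and coming back at 5: the roles of the two groups at C3 are exchanged. Wittig reaction of 2 with 4-tert-butoxybenzaldehyde should give tert-butyl (2E)-3-(4-tert-butoxyphenyl)prop-2-enoate F3, a simple enoate with no 1,6-pathway. Rhodium/(R)-BINAP-catalysed 1,4-addition of (2-methylprop-1-en-1-yl)boronic acid then installs the alkenyl group; the antipodal ligand is needed because aryl and alkenyl have changed places, and the product is 5.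

3. Step 3. The allylic oxidation may stall, attack the other methyl, over-oxidise, or cost tert-butyl groups through selenous acid. Fallback, setting out from 5 and coming back at 7: the isopropylidene is cut off and the enal rebuilt. Ozonolysis of 5 (O3, CH2Cl2, −78 °C, indicator dye; Me2S) should give tert-butyl (3R)-3-(4-tert-butoxyphenyl)-4-oxobutanoate F4, which is used at once because the α-aryl aldehyde is configurationally labile. Wittig reaction with 2-(triphenyl-λ5-phosphanylidene)propanal in toluene then gives the (E)-enal 7.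

**Further compounds**

F1 | step 9 | (3E,5S)-7-tert-butoxy-5-(4-tert-butoxyphenyl)-2-(4-methoxy-2-oxo-2H-pyran-6-yl)-3-methyl-7-oxohept-3-enoic acid (both C2 epimers) | COc1cc(C(C(=O)O)/C(C)=C/[C@@H](c2ccc(OC(C)(C)C)cc2)CC(=O)OC(C)(C)C)oc(=O)c1
F2 | step 9 | tert-butyl (3S,4E)-3-(4-tert-butoxyphenyl)-7-chloro-6-(4-methoxy-2-oxo-2H-pyran-6-yl)-5-methyl-7-oxohept-4-enoate (both C6 epimers) | COc1cc(C(C(=O)Cl)/C(C)=C/[C@@H](c2ccc(OC(C)(C)C)cc2)CC(=O)OC(C)(C)C)oc(=O)c1
F3 | step 2 | tert-butyl (2E)-3-(4-tert-butoxyphenyl)prop-2-enoate | CC(C)(C)OC(=O)/C=C/c1ccc(OC(C)(C)C)cc1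
F4 | step 3 | tert-butyl (3R)-3-(4-tert-butoxyphenyl)-4-oxobutanoate | O=C[C@@H](c1ccc(OC(C)(C)C)cc1)CC(=O)OC(C)(C)C
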